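**Assumption:** (R)-(5-oxotetrahydrofuran-2-yl)methyl tosylate (13) is taken as a catalogue chiral-pool reagent; if not, it is one step (TsCl, pyridine) from commercial (R)-5-(hydroxymethyl)dihydrofuran-2(3H)-one.

**Numbering used:** ring N1, C2 (CH2OH), C3, C4, C5 (side chain); side chain C1'–C13'. By CIP analysis the target is (2R,3R,4R,5R,1'R,10'S).

## Retrosynthetic overview

1. Broussonetine S ⇐ one-pot hydrogenation/hydrogenolysis of the C3'=C4' cross-metathesis product of pyrrolidine homoallylic alcohol 12 and (S)-undec-10-ene-1,4-diol 16.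
2. 12 ⇐ Brown allylation (sets C1') of N-Cbz aldehyde 10 ⇐ ozonolysis of the 5-vinylpyrrolidine ⇐ vinylMgBr addition (sets C5, trans) to the D-arabinose-derived cyclic nitrone 5.
3. The only ring formed is the pyrrolidine, closed as nitrone 5 by intramolecular N-alkylation of an oximate onto a C4 iodide (double inversion, net retention); C2, C3, C4 come from D-arabinose.
4. 16 ⇐ LiAlH4 opening of lactone 15 ⇐ cuprate displacement on the D-glutamic-acid-derived tosylate 13 (C10' from the chiral pool).

## Route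

**Step 1**
Reactants: 1, 2,3,5-tri-O-benzyl-D-arabinofuranose; 2, O-(tert-butyldiphenylsilyl)hydroxylamine
Product: 3, 2,3,5-tri-O-benzyl-D-arabinose O-TBDPS oxime (open chain, E/Z mixture, free 4-OH)
Conditions: TBDPSONH2, PPTS (cat.), MgSO4, toluene, 110 °C
Reagents that add atoms: O-(tert-butyldiphenylsilyl)hydroxylamine, NO[Si](c1ccccc1)(c1ccccc1)C(C)(C)C
Why: Oxime-ether condensation on the open-chain aldehyde tautomer of the lactol opens the furanose and frees O4–H without touching a stereocentre.

**Step 2**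
Reactants: 3
Product: 4, 2,3,5-tri-O-benzyl-4-deoxy-4-iodo-L-xylose O-TBDPS oxime (C4 inverted)
Conditions: I2, PPh3, imidazole, toluene, 80 °C
Reagents that add atoms: iodine, II
Why: Garegg–Samuelsson (Appel-type) iodination; iodide displaces the alkoxyphosphonium by SN2, inverting C4.

**Step 3**
Reactants: 4
Product: 5, (2R,3R,4R)-3,4-bis(benzyloxy)-2-[(benzyloxy)methyl]-3,4-dihydro-2H-pyrrole 1-oxide (D-arabino cyclic nitrone)
Conditions: TBAF, THF, reflux
Reagents that add atoms: none
Why: Desilylation gives the oximate, whose nitrogen displaces iodide intramolecularly (5-exo-tet SN2, second inversion), forming the ring with net retention at the future C2.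

**Step 4**
Reactants: 5; 6, vinylmagnesium bromide
Product: 7, (2R,3R,4R,5R)-3,4-bis(benzyloxy)-2-[(benzyloxy)methyl]-5-vinylpyrrolidin-1-ol
Conditions: vinylMgBr, THF, −78 → 0 °C
Reagents that add atoms: vinylmagnesium bromide, C=C[Mg]Br
Why: Grignard addition to the nitrone C=N occurs anti to the adjacent OBn group, setting C5 (R) as the all-trans, 2,5-trans (DMDP-type) isomer.

**Step 5**
Reactants: 7
Product: 8, (2R,3R,4R,5R)-3,4-bis(benzyloxy)-2-[(benzyloxy)methyl]-5-vinylpyrrolidine
Conditions: Zn, Cu(OAc)2 (cat.), AcOH/H2O, rt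
Reagents that add atoms: none
Why: Dissolving-metal N–O reduction of the hydroxylamine; the vinyl group and benzyl ethers are inert.

**Step 6**
Reactants: 8
Product: 9, benzyl (2R,3R,4R,5R)-3,4-bis(benzyloxy)-2-[(benzyloxy)methyl]-5-vinylpyrrolidine-1-carboxylate
Conditions: CbzCl, NaHCO3, THF/H2O, 0 °C → rt
Reagents that add atoms: benzyl chloroformate, O=C(Cl)OCc1ccccc1
Why: Schotten–Baumann N-acylation; the carbamate prevents N-oxidation by ozone, stabilises the α-amino aldehyde, and leaves in the final hydrogenolysis.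

**Step 7**
Reactants: 9
Product: 10, benzyl (2S,3R,4R,5R)-3,4-bis(benzyloxy)-5-[(benzyloxy)methyl]-2-formylpyrrolidine-1-carboxylate
Conditions: O3, CH2Cl2, −78 °C; then PPh3; used crude
Reagents that add atoms: ozone, [O-][O+]=O
Why: Ozonolysis with reductive work-up cleaves the vinyl group to the C1' aldehyde; the formyl group is trans to the neighbouring OBn (the more stable epimer), and the descriptor change is only a CIP priority effect.

**Step 8**
Reactants: 10; 11, allylmagnesium bromide
Product: 12, benzyl (2R,3R,4R,5R)-3,4-bis(benzyloxy)-2-[(benzyloxy)methyl]-5-[(1R)-1-hydroxybut-3-en-1-yl]pyrrolidine-1-carboxylate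
Conditions: (+)-Ipc2BOMe [from (−)-α-pinene], allylMgBr, Et2O, 0 °C → rt; then 10, −78 °C; pH 7 buffer, H2O2
Reagents that add atoms: allylmagnesium bromide, C=CC[Mg]Br (delivered as (+)-Ipc2B-allyl)
Why: Brown asymmetric allylboration through a chair Zimmerman–Traxler transition state; the (−)-α-pinene-derived reagent adds to the Re face to give (1'R), which is also the Felkin–Anh (anti amino alcohol) sense, so the case is matched.

**Step 9**
Reactants: 13, (R)-(5-oxotetrahydrofuran-2-yl)methyl 4-methylbenzenesulfonate; 14, 6-bromohex-1-ene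
Product: 15, (S)-5-(hept-6-en-1-yl)dihydrofuran-2(3H)-one
Conditions: 14, Mg, THF; CuBr·SMe2 (0.5 equiv per RMgBr), −45 °C; then 13, −45 → −20 °C
Reagents that add atoms: 6-bromohex-1-ene, BrCCCCC=C (as its magnesium cuprate)
Why: Cuprate SN2 displacement of the primary tosylate, with the lactone spared at low temperature; the stereocentre is untouched (R → S is a CIP priority change only).

**Step 10**
Reactants: 15
Product: 16, (S)-undec-10-ene-1,4-diol
Conditions: LiAlH4, THF, 0 °C → rt
Reagents that add atoms: none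
Why: Hydride reduction of the lactone to the 1,4-diol; the isolated alkene and the carbinol centre (future C10') are unaffected.

**Step 11**
Reactants: 12; 16 (3 equiv)
Product: 17, benzyl (2R,3R,4R,5R)-3,4-bis(benzyloxy)-2-[(benzyloxy)methyl]-5-[(1R,3E,10S)-1,10,13-trihydroxytridec-3-en-1-yl]pyrrolidine-1-carboxylate (E major; E/Z irrelevant)
Conditions: Grubbs II (10 mol %), CH2Cl2, 40 °C
Reagents that add atoms: (S)-undec-10-ene-1,4-diol, OCCC[C@@H](O)CCCCCC=C
Why: Ru-catalysed olefin cross-metathesis of two unhindered terminal alkenes, driven by ethylene loss and excess 16; free hydroxyls and the carbamate are tolerated.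

**Step 12**
Reactants: 17
Product: 18, broussonetine S
Conditions: H2 (1 atm), 10% Pd/C, MeOH, 1 M HCl, rt; Dowex 50WX8 (H+), elute aq NH3
Reagents that add atoms: none
Why: One catalytic hydrogenation saturates the C3'=C4' alkene and hydrogenolyses the three benzyl ethers and the Cbz group; no stereocentre is affected.

## Compound list

1 | 2,3,5-tri-O-benzyl-D-arabinofuranose | OC1O[C@H](COCc2ccccc2)[C@@H](OCc2ccccc2)[C@@H]1OCc1ccccc1 | starting material
2 | O-(tert-butyldiphenylsilyl)hydroxylamine | NO[Si](c1ccccc1)(c1ccccc1)C(C)(C)C | starting material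
3 | 2,3,5-tri-O-benzyl-D-arabinose O-TBDPS oxime | CC(C)(C)[Si](c1ccccc1)(c1ccccc1)ON=C[C@@H](OCc1ccccc1)[C@H](OCc1ccccc1)[C@H](O)COCc1ccccc1 | intermediate
4 | 2,3,5-tri-O-benzyl-4-deoxy-4-iodo-L-xylose O-TBDPS oxime | CC(C)(C)[Si](c1ccccc1)(c1ccccc1)ON=C[C@@H](OCc1ccccc1)[C@H](OCc1ccccc1)[C@@H](I)COCc1ccccc1 | intermediate
5 | (2R,3R,4R)-3,4-bis(benzyloxy)-2-[(benzyloxy)methyl]-3,4-dihydro-2H-pyrrole 1-oxide | C1=[N+]([O-])[C@H](COCc2ccccc2)[C@@H](OCc2ccccc2)[C@@H]1OCc1ccccc1 | intermediate
6 | vinylmagnesium bromide | C=C[Mg]Br | starting material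
7 | (2R,3R,4R,5R)-3,4-bis(benzyloxy)-2-[(benzyloxy)methyl]-5-vinylpyrrolidin-1-ol | C=C[C@H]1N(O)[C@H](COCc2ccccc2)[C@@H](OCc2ccccc2)[C@@H]1OCc1ccccc1 | intermediate
8 | (2R,3R,4R,5R)-3,4-bis(benzyloxy)-2-[(benzyloxy)methyl]-5-vinylpyrrolidine | C=C[C@H]1N[C@H](COCc2ccccc2)[C@@H](OCc2ccccc2)[C@@H]1OCc1ccccc1 | intermediate
9 | benzyl (2R,3R,4R,5R)-3,4-bis(benzyloxy)-2-[(benzyloxy)methyl]-5-vinylpyrrolidine-1-carboxylate | C=C[C@H]1N(C(=O)OCc2ccccc2)[C@H](COCc2ccccc2)[C@@H](OCc2ccccc2)[C@@H]1OCc1ccccc1 | intermediate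
10 | benzyl (2S,3R,4R,5R)-3,4-bis(benzyloxy)-5-[(benzyloxy)methyl]-2-formylpyrrolidine-1-carboxylate | O=C[C@H]1N(C(=O)OCc2ccccc2)[C@H](COCc2ccccc2)[C@@H](OCc2ccccc2)[C@@H]1OCc1ccccc1 | intermediate
11 | allylmagnesium bromide | C=CC[Mg]Br | starting material
12 | benzyl (2R,3R,4R,5R)-3,4-bis(benzyloxy)-2-[(benzyloxy)methyl]-5-[(1R)-1-hydroxybut-3-en-1-yl]pyrrolidine-1-carboxylate | C=CC[C@@H](O)[C@H]1N(C(=O)OCc2ccccc2)[C@H](COCc2ccccc2)[C@@H](OCc2ccccc2)[C@@H]1OCc1ccccc1 | intermediate
13 | (R)-(5-oxotetrahydrofuran-2-yl)methyl 4-methylbenzenesulfonate | Cc1ccc(cc1)S(=O)(=O)OC[C@H]1CCC(=O)O1 | starting material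
14 | 6-bromohex-1-ene | BrCCCCC=C | starting material
15 | (S)-5-(hept-6-en-1-yl)dihydrofuran-2(3H)-one | C=CCCCCC[C@H]1CCC(=O)O1 | intermediate
16 | (S)-undec-10-ene-1,4-diol | OCCC[C@@H](O)CCCCCC=C | intermediate
17 | benzyl (2R,3R,4R,5R)-3,4-bis(benzyloxy)-2-[(benzyloxy)methyl]-5-[(1R,3E,10S)-1,10,13-trihydroxytridec-3-en-1-yl]pyrrolidine-1-carboxylate | OCCC[C@@H](O)CCCCC/C=C/C[C@@H](O)[C@H]1N(C(=O)OCc2ccccc2)[C@H](COCc2ccccc2)[C@@H](OCc2ccccc2)[C@@H]1OCc1ccccc1 | intermediate
18 | broussonetine S, (2R,3R,4R,5R)-2-(hydroxymethyl)-5-[(1R,10S)-1,10,13-trihydroxytridecyl]pyrrolidine-3,4-diol | OCCC[C@@H](O)CCCCCCCC[C@@H](O)[C@H]1N[C@H](CO)[C@@H](O)[C@@H]1O | target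

## Summary

**Total steps:** 12
**Longest linear sequence:** 10 (steps 1–8, 11, 12); the side-chain branch is steps 9–10.

**Three steps most likely to fail**

1. **Step 8, Brown allylation of the α-amino aldehyde.** Risks are epimerisation of 10, insufficient dr at C1', and cyclic carbamate formation. Fallback: set C1' by reduction instead of C–C addition. Add the lithium acetylide of the bis-silylated alkyne analogue of the side chain to 10, oxidise to the ynone, and reduce under catalyst control (CBS or Noyori transfer hydrogenation); the final hydrogenation saturates the alkyne and no metathesis is needed.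
2. **Step 9, cuprate displacement of the tosylate next to a lactone.** Risks are carbonyl attack and a sluggish SN2. Fallback: switch to an epoxide opening. Treat 13 with NaOMe/MeOH to give methyl (R)-4,5-epoxypentanoate, open at the terminal carbon with hex-5-enylMgBr and catalytic CuI, and relactonise with acid to 15; the stereocentre is again untouched.
3. **Step 11, cross-metathesis of two type I alkenes.** Risks are homodimerisation, olefin migration, and Ru chelation by the homoallylic alcohol/carbamate. Fallback: form C1'–C2' by carbonyl addition. Add the full-length Grignard reagent BrMg(CH2)8CH(OTBS)(CH2)3OTBS to aldehyde 10 (Felkin–Anh control, corrected by oxidation and chelation-controlled reduction if needed), then desilylate and hydrogenolyse.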